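A direct plan would build the C7 chain by carbonyl chemistry. An aldol condensation would give the benzyl-protected cross-conjugated dienone A1, an amine-catalysed conjugate addition of cumene hydroperoxide would set C5 in peroxide A2, hydrogenation would give the free β-hydroxy ketone A3, and a syn-selective borohydride reduction would finish. Its weakest steps would be:
- the conjugate peroxidation of A1: it has no precedent on a dienone, must choose one of two enone arms and one face, and would leave C5, the only source of absolute configuration, to chance;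
- the global hydrogenation to A3 before the chain is finished: it would free the air-sensitive catechol on a β-hydroxy ketone that is prone to retro-aldol cleavage and dehydration;
- the chelation-controlled reduction as last step on the unprotected triphenol A3: the catechol competes for boron, and the most precious material would be staked on a diastereoselective step.

**Plan of the new route.** The retrosynthesis takes both hydroxyl groups back to C–B bonds, cuts C4–C5 between a boron-bound C4 and a carbenoid C5, returns C3–B and C4–B to a terminal alkene C3=C4, and cuts C1–C2 as a benzyl–allyl coupling. The feature that allows this is the unsubstituted methylene C4 between the carbinol carbons C3 and C5, each carrying only an unbranched 2-arylethyl arm. C3–C4 is therefore the image of a monosubstituted alkene (diboration gives a hindered secondary boron on C3 and an open primary boron on C4), and C5 is the O-bearing CH2 of a 3-arylpropanol that can be lithiated under sparteine control. No ring is formed; rings A (3,4-dihydroxy-5-methoxyphenyl) and B (4-hydroxyphenyl) are bought. The chain never holds a carbonyl group, so there is no dienone, no choice between enone arms and no β-hydroxy ketone; each stereocentre is set by its own reagent on protected material, and the catechol is freed in the last step.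

Key step: step 7

Assumption: the (S,S) enantiomer of the TADDOL-derived phosphonite is taken to give the (S)-bis(boronate) 7; if the sense were the opposite, the (R,R) ligand would be used. (+)-Sparteine removes the pro-R hydrogen, the mirror image of the established behaviour of (−)-sparteine.

Step 1
Reactants: 1 3,4-dihydroxy-5-methoxybenzaldehyde (5-hydroxyvanillin)
Product: 2 3,4-bis(benzyloxy)-5-methoxybenzaldehyde
Conditions: BnBr (2.3 equiv), K2CO3 (3 equiv), DMF, 60 °C, 6 h
Reagents that add atoms: benzyl bromide, BrCc1ccccc1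
Why: Williamson ether synthesis on both catechol phenoxides; benzyl should survive the organomagnesium, boron and alkaline peroxide steps and leaves by hydrogenolysis at the very end.

Step 2
Reactants: 2 3,4-bis(benzyloxy)-5-methoxybenzaldehyde
Product: 3 [3,4-bis(benzyloxy)-5-methoxyphenyl]methanol
Conditions: NaBH4 (1 equiv), MeOH/THF (1:1), 0 °C, 1 h
Reagents that add atoms: none
Why: Borohydride reduction of the aryl aldehyde to the benzylic alcohol, with the benzyl ethers untouched.

Step 3
Reactants: 3 [3,4-bis(benzyloxy)-5-methoxyphenyl]methanol; 4 allylmagnesium bromide (prop-2-en-1-ylmagnesium bromide)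
Product: 6 1,2-bis(benzyloxy)-5-(but-3-en-1-yl)-3-methoxybenzene, via benzylic chloride 5 (not isolated)
Conditions: SOCl2 (1.2 equiv), CH2Cl2, 0 °C, 1 h; evaporation; 4 (1.5 equiv, 1 M in Et2O), THF, 0 to 23 °C, 3 h
Reagents that add atoms: thionyl chloride, O=S(Cl)Cl (its chlorine is found only in 5)
Why: Chlorination of the electron-rich benzylic alcohol, then Wurtz-type substitution of the unpurified chloride by the allyl Grignard reagent, which forms C1–C2 and delivers the terminal alkene whose carbons become C3 and C4.

Step 4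
Reactants: 6 1,2-bis(benzyloxy)-5-(but-3-en-1-yl)-3-methoxybenzene
Product: 7 2,2'-{(2S)-4-[3,4-bis(benzyloxy)-5-methoxyphenyl]butane-1,2-diyl}bis(4,4,5,5-tetramethyl-1,3,2-dioxaborolane)
Conditions: Pt(dba)3 (1 mol%), (S,S)-TADDOL-derived phenylphosphonite with 3,5-diethylphenyl groups (1.2 mol%), B2pin2 (1.05 equiv), THF, 80 °C, 30 min; then 6, 60 °C, 12 h
Reagents that add atoms: bis(pinacolato)diboron, CC1(C)OB(OC1(C)C)B1OC(C)(C)C(C)(C)O1
Why: Enantioselective platinum-catalysed alkene diboration, in which B–B adds oxidatively to zerovalent platinum, the terminal alkene inserts face-selectively under control of the phosphonite and reductive elimination delivers both boryl groups syn, so the catalyst sets C3 (S here, the geometry of 3R in the target) on a monosubstituted alkene with a remote aryl group, the standard substrate class of this reaction.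

Step 5
Reactants: 8 3-(4-hydroxyphenyl)propan-1-ol
Product: 9 3-{4-[(tert-butyldimethylsilyl)oxy]phenyl}propan-1-ol
Conditions: NaH (1.0 equiv), THF, 0 °C, 30 min; TBSCl (1.0 equiv), 0 to 23 °C, 2 h
Reagents that add atoms: tert-butyldimethylsilyl chloride, CC(C)(C)[Si](C)(C)Cl
Why: Chemoselective O-silylation, since one equivalent of base deprotonates only the far more acidic phenol; a silyl ether is chosen over a benzyl ether so that ring B offers no benzylic ether hydrogen to sec-butyllithium later.

Step 6
Reactants: 9 3-{4-[(tert-butyldimethylsilyl)oxy]phenyl}propan-1-ol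
Product: 10 3-{4-[(tert-butyldimethylsilyl)oxy]phenyl}propyl 2,4,6-triisopropylbenzoate
Conditions: 2,4,6-triisopropylbenzoic acid (1.1 equiv), PPh3 (1.2 equiv), DIAD (1.2 equiv), THF, 0 to 23 °C, 12 h
Reagents that add atoms: 2,4,6-triisopropylbenzoic acid, CC(C)c1cc(C(C)C)c(C(=O)O)c(C(C)C)c1
Why: Mitsunobu esterification of the primary alcohol, giving a hindered benzoate whose shielded carbonyl resists sec-butyllithium, directs α-lithiation and later serves as leaving group.

Step 7
Reactants: 10 3-{4-[(tert-butyldimethylsilyl)oxy]phenyl}propyl 2,4,6-triisopropylbenzoate; 7 2,2'-{(2S)-4-[3,4-bis(benzyloxy)-5-methoxyphenyl]butane-1,2-diyl}bis(4,4,5,5-tetramethyl-1,3,2-dioxaborolane)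
Product: 13 2,2'-{(3R,5S)-1-[3,4-bis(benzyloxy)-5-methoxyphenyl]-7-{4-[(tert-butyldimethylsilyl)oxy]phenyl}heptane-3,5-diyl}bis(4,4,5,5-tetramethyl-1,3,2-dioxaborolane), via lithiated benzoate 11 (not isolated), via boron ate complex 12 (not isolated)
Conditions: 10 (1.3 equiv), (+)-sparteine (1.3 equiv), s-BuLi (1.25 equiv), Et2O, −78 °C, 5 h; 7 (1.0 equiv) in Et2O, −78 °C, 2 h; then 35 °C, 14 h; cold 1 M HCl wash
Reagents that add atoms: sec-butyllithium, [Li]C(C)CC (its lithium is found only in 11 and 12)
Why: sec-Butyllithium bound to (+)-sparteine removes the pro-R hydrogen next to the benzoate oxygen of 10 to give the configurationally stable (R)-lithio benzoate 11, which attacks the primary boron of 7 with retention to give ate complex 12; on warming, the C4 methylene migrates from boron to C5 anti to the departing benzoate (1,2-metallate rearrangement, inversion at C5), which forms the C4–C5 bond and leaves boron on C5. The closest known reaction type is the lithiation–borylation homologation of 1,2-bis(boronic esters) at the primary boron with sparteine-lithiated primary 2,4,6-triisopropylbenzoates. No ring is closed. The new stereocentre C5 (S) is set by the sparteine enantiomer alone through two stereospecific events (retentive borylation, invertive migration) and is independent of C3, whose C–B bond is a spectator. The step needs site selection between the two boron atoms and no second homologation; the first is secured by the steric gap between the open primary boronate and the branched secondary one towards a bulky lithiated benzoate, the second by the same hindrance of the new secondary boronates and by stoichiometry, while 10 offers no other acidic C–H because ring B carries a silyl and not a benzyl ether. As two independent reagent-controlled selections are multiplied, the stray material should be mainly the separable anti diastereomer rather than the enantiomer.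

Step 8
Reactants: 13 2,2'-{(3R,5S)-1-[3,4-bis(benzyloxy)-5-methoxyphenyl]-7-{4-[(tert-butyldimethylsilyl)oxy]phenyl}heptane-3,5-diyl}bis(4,4,5,5-tetramethyl-1,3,2-dioxaborolane)
Product: 15 (3R,5S)-1-[3,4-bis(benzyloxy)-5-methoxyphenyl]-7-(4-hydroxyphenyl)heptane-3,5-diol, via silyl ether diol 14 (not isolated)
Conditions: H2O2 (30% aq.), NaOH (2 M aq.), THF, 0 to 23 °C, 2 h; aq. Na2S2O3; MeOH added, 23 °C, 6 h; aq. NH4Cl to pH 7
Reagents that add atoms: hydrogen peroxide, OO
Why: Alkaline peroxide oxidation of both C–B bonds by migration of carbon from boron to oxygen with retention, so 3R and 5S appear unchanged as the syn diol; the remaining hydroxide in methanol then cleaves the base-labile phenolic silyl ether, while the benzyl ethers keep the catechol away from the oxidant.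

Step 9
Reactants: 15 (3R,5S)-1-[3,4-bis(benzyloxy)-5-methoxyphenyl]-7-(4-hydroxyphenyl)heptane-3,5-diol
Product: 16 (3R,5S)-1-(3,4-dihydroxy-5-methoxyphenyl)-7-(4-hydroxyphenyl)heptane-3,5-diol
Conditions: H2 (1 atm), 10% Pd/C, EtOAc/EtOH (1:1), 23 °C, 6 h; filtration through Celite under argon
Reagents that add atoms: none
Why: Hydrogenolysis of the two aryl benzyl ethers under neutral conditions; the secondary alcohols are not benzylic and stay, and the air-sensitive catechol is released only in the last operation.

**Compound list**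

1 | 3,4-dihydroxy-5-methoxybenzaldehyde (5-hydroxyvanillin) | COc1cc(C=O)cc(O)c1O | starting material
2 | 3,4-bis(benzyloxy)-5-methoxybenzaldehyde | COc1cc(C=O)cc(OCc2ccccc2)c1OCc1ccccc1 | intermediate
3 | [3,4-bis(benzyloxy)-5-methoxyphenyl]methanol | COc1cc(CO)cc(OCc2ccccc2)c1OCc1ccccc1 | intermediate
4 | allylmagnesium bromide | C=CC[Mg]Br | starting material
5 | 1,2-bis(benzyloxy)-5-(chloromethyl)-3-methoxybenzene (not isolated) | COc1cc(CCl)cc(OCc2ccccc2)c1OCc1ccccc1 | intermediate
6 | 1,2-bis(benzyloxy)-5-(but-3-en-1-yl)-3-methoxybenzene | COc1cc(CCC=C)cc(OCc2ccccc2)c1OCc1ccccc1 | intermediate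
7 | 2,2'-{(2S)-4-[3,4-bis(benzyloxy)-5-methoxyphenyl]butane-1,2-diyl}bis(4,4,5,5-tetramethyl-1,3,2-dioxaborolane) | COc1cc(CC[C@@H](B2OC(C)(C)C(C)(C)O2)CB2OC(C)(C)C(C)(C)O2)cc(OCc2ccccc2)c1OCc1ccccc1 | intermediate
8 | 3-(4-hydroxyphenyl)propan-1-ol | OCCCc1ccc(O)cc1 | starting material
9 | 3-{4-[(tert-butyldimethylsilyl)oxy]phenyl}propan-1-ol | CC(C)(C)[Si](C)(C)Oc1ccc(CCCO)cc1 | intermediate
10 | 3-{4-[(tert-butyldimethylsilyl)oxy]phenyl}propyl 2,4,6-triisopropylbenzoate | CC(C)c1cc(C(C)C)c(C(=O)OCCCc2ccc(O[Si](C)(C)C(C)(C)C)cc2)c(C(C)C)c1 | intermediate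
11 | (1R)-3-{4-[(tert-butyldimethylsilyl)oxy]phenyl}-1-lithiopropyl 2,4,6-triisopropylbenzoate, (+)-sparteine complex (not isolated) | [Li][C@H](CCc1ccc(O[Si](C)(C)C(C)(C)C)cc1)OC(=O)c1c(C(C)C)cc(C(C)C)cc1C(C)C | intermediate
12 | lithium ate complex of the primary boron of 7 carrying the (1R)-3-{4-[(tert-butyldimethylsilyl)oxy]phenyl}-1-[(2,4,6-triisopropylbenzoyl)oxy]propyl group, (2S) centre of 7 unchanged (not isolated) | COc1cc(CC[C@@H](B2OC(C)(C)C(C)(C)O2)C[B-]2(OC(C)(C)C(C)(C)O2)[C@H](CCc2ccc(O[Si](C)(C)C(C)(C)C)cc2)OC(=O)c2c(C(C)C)cc(C(C)C)cc2C(C)C)cc(OCc2ccccc2)c1OCc1ccccc1.[Li+] | intermediate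
13 | 2,2'-{(3R,5S)-1-[3,4-bis(benzyloxy)-5-methoxyphenyl]-7-{4-[(tert-butyldimethylsilyl)oxy]phenyl}heptane-3,5-diyl}bis(4,4,5,5-tetramethyl-1,3,2-dioxaborolane) | COc1cc(CC[C@@H](B2OC(C)(C)C(C)(C)O2)C[C@@H](B2OC(C)(C)C(C)(C)O2)CCc2ccc(O[Si](C)(C)C(C)(C)C)cc2)cc(OCc2ccccc2)c1OCc1ccccc1 | intermediate
14 | (3R,5S)-1-[3,4-bis(benzyloxy)-5-methoxyphenyl]-7-{4-[(tert-butyldimethylsilyl)oxy]phenyl}heptane-3,5-diol (not isolated) | COc1cc(CC[C@@H](O)C[C@@H](O)CCc2ccc(O[Si](C)(C)C(C)(C)C)cc2)cc(OCc2ccccc2)c1OCc1ccccc1 | intermediate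
15 | (3R,5S)-1-[3,4-bis(benzyloxy)-5-methoxyphenyl]-7-(4-hydroxyphenyl)heptane-3,5-diol | COc1cc(CC[C@@H](O)C[C@@H](O)CCc2ccc(O)cc2)cc(OCc2ccccc2)c1OCc1ccccc1 | intermediate
16 | (3R,5S)-1-(3,4-dihydroxy-5-methoxyphenyl)-7-(4-hydroxyphenyl)heptane-3,5-diol | COc1cc(CC[C@@H](O)C[C@@H](O)CCc2ccc(O)cc2)cc(O)c1O | target

**Step count.** Total: 9 steps. Longest linear sequence: 7 steps (steps 1, 2, 3, 4, 7, 8, 9); steps 5 and 6 form the second branch.

**Steps most likely to fail, with fallbacks**

Step 7. The lithiated benzoate could attack the secondary boron, the product could be homologated a second time, the 1,2-migration could be sluggish, or the lithiated benzoate could lose configuration. The fallback sets out from 9 and 5 and comes back at 15.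
- Alcohol 9 would be allylated from the alcohol oxidation level by iridium-catalysed transfer-hydrogenative allylation (Krische allylation: [Ir(cod)Cl]2, the BINAP enantiomer that gives the S alcohol, 4-chloro-3-nitrobenzoic acid, Cs2CO3, allyl acetate, THF, 100 °C) to (3S)-1-{4-[(tert-butyldimethylsilyl)oxy]phenyl}hex-5-en-3-ol F1.
- Boc2O and DMAP would give tert-butyl (3S)-1-{4-[(tert-butyldimethylsilyl)oxy]phenyl}hex-5-en-3-yl carbonate F2.
- Iodocarbonate cyclisation (IBr, toluene, −85 °C) would form the second C–O bond 1,3-syn through a chair with both substituents equatorial, giving (4S,6S)-4-(iodomethyl)-6-(2-{4-[(tert-butyldimethylsilyl)oxy]phenyl}ethyl)-1,3-dioxan-2-one F3.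
- K2CO3 in MeOH would open the carbonate, close the epoxide and remove the aryl silyl ether to give (2S)-4-(4-hydroxyphenyl)-1-[(2S)-oxiran-2-yl]butan-2-ol F4.
- The Grignard reagent {[3,4-bis(benzyloxy)-5-methoxyphenyl]methyl}magnesium chloride F5 (from 5 and Mg in THF, used in excess to cover the phenol and the alcohol) with CuI (10 mol%) would open the epoxide at its CH2 group, forming C1–C2 and giving 15.

Step 4. Face selection or conversion in the diboration could be insufficient, which would show later as the anti diastereomer. The fallback sets out from 6 and comes back at 7.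
- Cross-metathesis of 6 with vinylboronic acid pinacol ester (second-generation Grubbs catalyst, RuCl2(=CHPh)(H2IMes)(PCy3), CH2Cl2, 40 °C) would give 2-{(1E)-4-[3,4-bis(benzyloxy)-5-methoxyphenyl]but-1-en-1-yl}-4,4,5,5-tetramethyl-1,3,2-dioxaborolane F6.
- Enantioselective copper-catalysed boron–copper addition with protonation (CuCl, a chiral N-heterocyclic carbene precursor of the enantiomer that gives S, NaOtBu, B2pin2, MeOH, THF) would place the new boron on C3 and copper, then hydrogen, on the boron-bearing C4, giving 7.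

Step 3. The electron-rich benzylic chloride could dimerise in a Wurtz-type side reaction or decompose before it couples. The fallback sets out from 2 and 4 and comes back at 6.
- Addition of 4 to aldehyde 2 (THF, 0 °C) would give racemic 1-[3,4-bis(benzyloxy)-5-methoxyphenyl]but-3-en-1-ol F7.
- Ionic hydrogenation (Et3SiH, BF3·OEt2, CH2Cl2, −78 to −20 °C) would remove the benzylic hydroxyl through the alkoxy-stabilised benzylic cation and give 6.

**Further compounds**

F1 | step 7 | (3S)-1-{4-[(tert-butyldimethylsilyl)oxy]phenyl}hex-5-en-3-ol | C=CC[C@@H](O)CCc1ccc(O[Si](C)(C)C(C)(C)C)cc1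
F2 | step 7 | tert-butyl (3S)-1-{4-[(tert-butyldimethylsilyl)oxy]phenyl}hex-5-en-3-yl carbonate | C=CC[C@@H](OC(=O)OC(C)(C)C)CCc1ccc(O[Si](C)(C)C(C)(C)C)cc1
F3 | step 7 | (4S,6S)-4-(iodomethyl)-6-(2-{4-[(tert-butyldimethylsilyl)oxy]phenyl}ethyl)-1,3-dioxan-2-one | IC[C@@H]1C[C@H](CCc2ccc(O[Si](C)(C)C(C)(C)C)cc2)OC(=O)O1
F4 | step 7 | (2S)-4-(4-hydroxyphenyl)-1-[(2S)-oxiran-2-yl]butan-2-ol | C1[C@@H](O1)C[C@@H](O)CCc1ccc(O)cc1
F5 | step 7 | {[3,4-bis(benzyloxy)-5-methoxyphenyl]methyl}magnesium chloride | COc1cc(C[Mg]Cl)cc(OCc2ccccc2)c1OCc1ccccc1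
F6 | step 4 | 2-{(1E)-4-[3,4-bis(benzyloxy)-5-methoxyphenyl]but-1-en-1-yl}-4,4,5,5-tetramethyl-1,3,2-dioxaborolane | COc1cc(CC/C=C/B2OC(C)(C)C(C)(C)O2)cc(OCc2ccccc2)c1OCc1ccccc1
F7 | step 3 | racemic 1-[3,4-bis(benzyloxy)-5-methoxyphenyl]but-3-en-1-ol | COc1cc(C(O)CC=C)cc(OCc2ccccc2)c1OCc1ccccc1
A1 | direct plan | (1E,4E)-1-[3,4-bis(benzyloxy)-5-methoxyphenyl]-7-[4-(benzyloxy)phenyl]hepta-1,4-dien-3-one | COc1cc(/C=C/C(=O)/C=C/CCc2ccc(OCc3ccccc3)cc2)cc(OCc2ccccc2)c1OCc1ccccc1
A2 | direct plan | (1E,5S)-1-[3,4-bis(benzyloxy)-5-methoxyphenyl]-7-[4-(benzyloxy)phenyl]-5-[(2-phenylpropan-2-yl)peroxy]hept-1-en-3-one | COc1cc(/C=C/C(=O)C[C@@H](OOC(C)(C)c2ccccc2)CCc2ccc(OCc3ccccc3)cc2)cc(OCc2ccccc2)c1OCc1ccccc1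
A3 | direct plan | (5S)-1-(3,4-dihydroxy-5-methoxyphenyl)-5-hydroxy-7-(4-hydroxyphenyl)heptan-3-one | COc1cc(CCC(=O)C[C@@H](O)CCc2ccc(O)cc2)cc(O)c1O
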